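The disconnection rests on ring A of the isocoumarin, a benzene ring that carries oxygen at C6 and C8 in a meta relationship, the lactone carbonyl (C1) on C8a beside C8, and C4 on C4a. Such a resorcylate is a dehydrogenated, carboxylated cyclohexane-1,3-dione: one dione oxygen is tied up as the enol ether of the ring B phenol (later O–C8), the other as a silyl enol ether (later O–C6). A [4+2] cycloaddition of this 1-aryloxy-3-silyloxycyclohexa-1,3-diene with the ynoate triple bond of methyl deca-2,4-diynoate, then expulsion of ethylene, makes the C8–C8a and C4a–C5 bonds and the aromatic ring A at once, leaving the second alkyne to close the pyranone.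

Key step: step 10

Assumption: 1,3-dimethoxy-5-pentylbenzene (olivetol dimethyl ether, 1) is taken as purchasable; otherwise it is one O-methylation (MeI, K2CO3) from olivetol.

Design notes:
- The target has no stereocentre.
- Ring B keeps its phenols as methyl ethers and its carboxyl group as a benzyl ester. The benzyl C–O bond should fall to BBr3 at low temperature together with the ethers, which a doubly ortho-substituted methyl ester would not do reliably.
- The diynoate is made by acylating a lithium diynide, so that no amine base meets a halopropiolate.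
- The silyl dienol ether is used crude, without aqueous work-up.

Step 1
Reactants: 1 1,3-dimethoxy-5-pentylbenzene (olivetol dimethyl ether)
Product: 2 2-bromo-1,5-dimethoxy-3-pentylbenzene
Conditions: NBS (1.0 equiv), MeCN, 0 °C to rt
Reagents that add atoms: N-bromosuccinimide, O=C1CCC(=O)N1Br
Why: Electrophilic aromatic bromination should take the position para to one methoxy group and ortho to the other (beside the pentyl chain) rather than the more crowded position between the two methoxy groups, the usual outcome for 5-alkylresorcinol dimethyl ethers.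

Step 2
Reactants: 2 2-bromo-1,5-dimethoxy-3-pentylbenzene; 3 benzyl chloroformate
Product: 5 benzyl 2,4-dimethoxy-6-pentylbenzoate, via aryllithium 4 (not isolated)
Conditions: n-BuLi, THF, −78 °C; then cannulated into 3 (1.5 equiv), THF, −78 °C to 0 °C
Reagents that add atoms: none
Why: Bromine–lithium exchange fixes the site of carboxylation, and inverse addition of the doubly ortho-substituted aryllithium to the chloroformate should stop at the ester (nucleophilic acyl substitution).

Step 3
Reactants: 5 benzyl 2,4-dimethoxy-6-pentylbenzoate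
Product: 6 benzyl 3-formyl-4,6-dimethoxy-2-pentylbenzoate
Conditions: Cl2CHOMe, TiCl4, CH2Cl2, −78 to 0 °C; H2O
Reagents that add atoms: dichloromethyl methyl ether, COC(Cl)Cl; water, O
Why: Rieche formylation (electrophilic aromatic substitution) should go to C5 of 5, which is para to the 2-methoxy and ortho to the 4-methoxy group, rather than to C3 between the two methoxy groups, the directing pattern of 2,4-dialkoxy-6-alkylbenzoates.

Step 4
Reactants: 6 benzyl 3-formyl-4,6-dimethoxy-2-pentylbenzoate
Product: 8 benzyl 3-hydroxy-4,6-dimethoxy-2-pentylbenzoate, via aryl formate 7 (not isolated)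
Conditions: mCPBA, CH2Cl2, 0 °C to rt; aq. NaHCO3/Na2S2O3 wash; then K2CO3 (cat.), MeOH, 0 °C
Reagents that add atoms: 3-chloroperoxybenzoic acid, O=C(OO)c1cccc(Cl)c1
Why: Baeyer–Villiger (Dakin-type) oxidation, in which the electron-rich aryl group migrates to oxygen and the resulting formate is methanolysed far faster than the doubly ortho-substituted benzyl ester.

Step 5
Reactants: 9 cyclohexane-1,3-dione
Product: 10 3-chlorocyclohex-2-en-1-one
Conditions: (COCl)2, DMF (cat.), CH2Cl2, 0 °C to rt
Reagents that add atoms: oxalyl chloride, O=C(Cl)C(=O)Cl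
Why: The enol of the 1,3-dione is converted into the vinylogous acid chloride by Vilsmeier-type activation with oxalyl chloride and DMF.

Step 6
Reactants: 8 benzyl 3-hydroxy-4,6-dimethoxy-2-pentylbenzoate; 10 3-chlorocyclohex-2-en-1-one
Product: 11 benzyl 4,6-dimethoxy-3-[(3-oxocyclohex-1-en-1-yl)oxy]-2-pentylbenzoate
Conditions: K2CO3, DMF, 60 °C
Reagents that add atoms: none
Why: Conjugate addition–elimination of the phenoxide on the β-chloro enone (vinylogous acyl substitution) should give the aryl vinylogous ester, the hindered phenoxide having no other productive path.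

Step 7
Reactants: 11 benzyl 4,6-dimethoxy-3-[(3-oxocyclohex-1-en-1-yl)oxy]-2-pentylbenzoate
Product: 13 benzyl 4,6-dimethoxy-2-pentyl-3-({3-[(trimethylsilyl)oxy]cyclohexa-1,3-dien-1-yl}oxy)benzoate, via lithium dienolate 12 (not isolated)
Conditions: LiN(iPr)2, THF, −78 °C; Me3SiCl, −78 °C to rt; pentane, filtration under Ar; used crude
Reagents that add atoms: chlorotrimethylsilane, C[Si](C)(C)Cl
Why: Kinetic deprotonation of a vinylogous ester by a lithium amide takes place at the α′ methylene (C6 of the enone), and O-silylation of the cross-conjugated enolate should give the 2-silyloxy diene (kinetic silyl enol ether formation).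

Step 8
Reactants: 14 1,4-bis(trimethylsilyl)buta-1,3-diyne; 15 1-iodopentane
Product: 17 trimethyl(nona-1,3-diyn-1-yl)silane, via lithium silylbutadiynide 16 (not isolated)
Conditions: MeLi·LiBr (1.0 equiv), THF, −78 °C to rt; then 15, DMPU, −78 °C to rt
Reagents that add atoms: none
Why: One equivalent of methyllithium cleaves a single C(sp)–Si bond of the bis-silyl diyne, and the lithium diynide is then alkylated by the primary iodide in an SN2 reaction assisted by DMPU.

Step 9
Reactants: 17 trimethyl(nona-1,3-diyn-1-yl)silane; 18 methyl chloroformate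
Product: 20 methyl deca-2,4-diynoate, via lithium nonadiynide 19 (not isolated)
Conditions: MeLi·LiBr (1.0 equiv), THF, −78 °C to rt; then cannulated into 18 (2 equiv), THF, −78 °C
Reagents that add atoms: none
Why: The remaining C(sp)–Si bond is cleaved in the same way and the lithium diynide is acylated by the chloroformate (nucleophilic acyl substitution), the standard entry to alk-2-ynoates.

Step 10
Reactants: 13 benzyl 4,6-dimethoxy-2-pentyl-3-({3-[(trimethylsilyl)oxy]cyclohexa-1,3-dien-1-yl}oxy)benzoate; 20 methyl deca-2,4-diynoate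
Product: 23 methyl 2-{3-[(benzyloxy)carbonyl]-4,6-dimethoxy-2-pentylphenoxy}-6-(hept-1-yn-1-yl)-4-hydroxybenzoate, via bicyclooctadiene adduct 21 (not isolated), via aryl silyl ether 22 (not isolated)
Conditions: 20 (2 equiv), BHT (cat.), toluene, sealed tube, 110 °C then 160 °C; then 1 M HCl, THF, 0 °C
Reagents that add atoms: none
Why: The electron-rich diene adds suprafacially to the ester-conjugated triple bond of 20 in a thermal, asynchronous [4+2] cycloaddition, and the bicyclo[2.2.2]octa-2,5-diene 21 then loses its saturated two-carbon bridge as ethylene by a retro-[4+2] reaction (Alder–Rickert sequence), which is irreversible because it creates the benzene ring. The closest known reaction type is the preparation of 2-alkoxy-4-hydroxybenzoates from 1-alkoxy-3-silyloxycyclohexa-1,3-dienes and alk-2-ynoates. Ring A is closed by intermolecular [4+2] annulation, four carbons (future C5, C6, C7, C8) coming from the diene and two (future C4a, C8a) from the alkyne, with the C4a–C5 and C8–C8a bonds formed. No stereocentre remains in 23, since the two bridgehead centres of racemic 21 are erased on aromatization. Regioselectivity is needed and follows from polarity: both oxygen donors place the largest HOMO coefficient on the unsubstituted CH terminus of the diene, which bonds to the β carbon of the ynoate, so that the ester carbon ends up next to the aryloxy-bearing carbon. Site selectivity between the two triple bonds is secured by the ester, which makes the C2–C3 alkyne the more electron-poor and less hindered dienophile, and the bridgehead aryloxy group cannot be eliminated, so that only ethylene can leave.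

Step 11
Reactants: 23 methyl 2-{3-[(benzyloxy)carbonyl]-4,6-dimethoxy-2-pentylphenoxy}-6-(hept-1-yn-1-yl)-4-hydroxybenzoate
Product: 24 benzyl 3-[(6-hydroxy-1-oxo-3-pentyl-1H-isochromen-8-yl)oxy]-4,6-dimethoxy-2-pentylbenzoate
Conditions: Cu(OTf)2 (10 mol%), CF3CO2H (2 equiv), ClCH2CH2Cl, 70 °C
Reagents that add atoms: none
Why: Acid-promoted 6-endo-dig cyclization of an ortho-alkynyl benzoate, in which the ester carbonyl oxygen (made electron-rich by the para hydroxyl and ortho aryloxy groups) attacks the alkyne carbon that bears the pentyl chain and the O-methyl group of the resulting 1-methoxyisochromenylium ion is passed on to trifluoroacetate.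

Step 12
Reactants: 24 benzyl 3-[(6-hydroxy-1-oxo-3-pentyl-1H-isochromen-8-yl)oxy]-4,6-dimethoxy-2-pentylbenzoate
Product: 25 4,6-dihydroxy-3-[(6-hydroxy-1-oxo-3-pentyl-1H-isochromen-8-yl)oxy]-2-pentylbenzoic acid (CNP0439913.0)
Conditions: BBr3 (8 equiv), CH2Cl2, −78 °C to rt; H2O, 0 °C
Reagents that add atoms: none
Why: Lewis-acid dealkylation, in which BBr3 cleaves the two aryl methyl ethers and the benzyl ester by bromide attack at the alkyl carbon while the diaryl ether and the enol lactone, which offer no alkyl C–O bond, should stay intact.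

Compound list

1 | 1,3-dimethoxy-5-pentylbenzene (olivetol dimethyl ether) | CCCCCc1cc(OC)cc(OC)c1 | starting material
2 | 2-bromo-1,5-dimethoxy-3-pentylbenzene | CCCCCc1cc(OC)cc(OC)c1Br | intermediate
3 | benzyl chloroformate | O=C(Cl)OCc1ccccc1 | starting material
4 | (2,4-dimethoxy-6-pentylphenyl)lithium | [Li]c1c(CCCCC)cc(OC)cc1OC | intermediate
5 | benzyl 2,4-dimethoxy-6-pentylbenzoate | CCCCCc1cc(OC)cc(OC)c1C(=O)OCc1ccccc1 | intermediate
6 | benzyl 3-formyl-4,6-dimethoxy-2-pentylbenzoate | CCCCCc1c(C=O)c(OC)cc(OC)c1C(=O)OCc1ccccc1 | intermediate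
7 | benzyl 3-(formyloxy)-4,6-dimethoxy-2-pentylbenzoate | CCCCCc1c(OC=O)c(OC)cc(OC)c1C(=O)OCc1ccccc1 | intermediate
8 | benzyl 3-hydroxy-4,6-dimethoxy-2-pentylbenzoate | CCCCCc1c(O)c(OC)cc(OC)c1C(=O)OCc1ccccc1 | intermediate
9 | cyclohexane-1,3-dione | O=C1CCCC(=O)C1 | starting material
10 | 3-chlorocyclohex-2-en-1-one | O=C1C=C(Cl)CCC1 | intermediate
11 | benzyl 4,6-dimethoxy-3-[(3-oxocyclohex-1-en-1-yl)oxy]-2-pentylbenzoate | CCCCCc1c(OC2=CC(=O)CCC2)c(OC)cc(OC)c1C(=O)OCc1ccccc1 | intermediate
12 | lithium 5-{3-[(benzyloxy)carbonyl]-4,6-dimethoxy-2-pentylphenoxy}cyclohexa-1,5-dien-1-olate | CCCCCc1c(OC2=CC(O[Li])=CCC2)c(OC)cc(OC)c1C(=O)OCc1ccccc1 | intermediate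
13 | benzyl 4,6-dimethoxy-2-pentyl-3-({3-[(trimethylsilyl)oxy]cyclohexa-1,3-dien-1-yl}oxy)benzoate | CCCCCc1c(OC2=CC(O[Si](C)(C)C)=CCC2)c(OC)cc(OC)c1C(=O)OCc1ccccc1 | intermediate
14 | 1,4-bis(trimethylsilyl)buta-1,3-diyne | C[Si](C)(C)C#CC#C[Si](C)(C)C | starting material
15 | 1-iodopentane | CCCCCI | starting material
16 | lithium 4-(trimethylsilyl)buta-1,3-diyn-1-ide | [Li]C#CC#C[Si](C)(C)C | intermediate
17 | trimethyl(nona-1,3-diyn-1-yl)silane | CCCCCC#CC#C[Si](C)(C)C | intermediate
18 | methyl chloroformate | COC(Cl)=O | starting material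
19 | lithium nona-1,3-diyn-1-ide | [Li]C#CC#CCCCCC | intermediate
20 | methyl deca-2,4-diynoate | CCCCCC#CC#CC(=O)OC | intermediate
21 | methyl 1-{3-[(benzyloxy)carbonyl]-4,6-dimethoxy-2-pentylphenoxy}-3-(hept-1-yn-1-yl)-5-[(trimethylsilyl)oxy]bicyclo[2.2.2]octa-2,5-diene-2-carboxylate (racemic; one enantiomer written) | COC(=O)C1=C(C#CCCCCC)[C@@H]2CC[C@@]1(Oc3c(OC)cc(OC)c(C(=O)OCc4ccccc4)c3CCCCC)C=C2O[Si](C)(C)C | intermediate
22 | methyl 2-{3-[(benzyloxy)carbonyl]-4,6-dimethoxy-2-pentylphenoxy}-6-(hept-1-yn-1-yl)-4-[(trimethylsilyl)oxy]benzoate | CCCCCC#Cc1cc(O[Si](C)(C)C)cc(Oc2c(OC)cc(OC)c(C(=O)OCc3ccccc3)c2CCCCC)c1C(=O)OC | intermediate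
23 | methyl 2-{3-[(benzyloxy)carbonyl]-4,6-dimethoxy-2-pentylphenoxy}-6-(hept-1-yn-1-yl)-4-hydroxybenzoate | CCCCCC#Cc1cc(O)cc(Oc2c(OC)cc(OC)c(C(=O)OCc3ccccc3)c2CCCCC)c1C(=O)OC | intermediate
24 | benzyl 3-[(6-hydroxy-1-oxo-3-pentyl-1H-isochromen-8-yl)oxy]-4,6-dimethoxy-2-pentylbenzoate | CCCCCc1cc2cc(O)cc(Oc3c(OC)cc(OC)c(C(=O)OCc4ccccc4)c3CCCCC)c2c(=O)o1 | intermediate
25 | 4,6-dihydroxy-3-[(6-hydroxy-1-oxo-3-pentyl-1H-isochromen-8-yl)oxy]-2-pentylbenzoic acid | CCCCCc1cc2cc(O)cc(Oc3c(O)cc(O)c(C(=O)O)c3CCCCC)c2c(=O)o1 | target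

Total step count: 12.
Longest linear sequence: 9 steps (steps 1, 2, 3, 4, 6, 7, 10, 11, 12, from 1 to 25).

Steps most likely to fail

Step 10. The cycloaddition at the crowded aryloxy-bearing diene terminus may be slow enough for [1,5]-hydrogen shifts in the diene, thermal oligomerization of the diyne or addition across the distal triple bond to compete. The fallback attaches the alkyne after the benzannulation. It sets out from 13 and runs the same cycloaddition–ethylene extrusion with methyl 3-bromopropiolate F1 (from methyl propiolate, N-bromosuccinimide and catalytic AgNO3 in acetone), a smaller and more electron-poor dienophile with a single triple bond. The adduct methyl 1-{3-[(benzyloxy)carbonyl]-4,6-dimethoxy-2-pentylphenoxy}-3-bromo-5-[(trimethylsilyl)oxy]bicyclo[2.2.2]octa-2,5-diene-2-carboxylate F2 should lose ethylene to the aryl silyl ether methyl 2-{3-[(benzyloxy)carbonyl]-4,6-dimethoxy-2-pentylphenoxy}-6-bromo-4-[(trimethylsilyl)oxy]benzoate F3. Acidic work-up should give methyl 2-{3-[(benzyloxy)carbonyl]-4,6-dimethoxy-2-pentylphenoxy}-6-bromo-4-hydroxybenzoate F4. Sonogashira coupling of this bromide with hept-1-yne (PdCl2(PPh3)2, CuI, Et3N, DMF, 60 °C) comes back to the route at 23.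

Step 11. The closure may take the 5-exo course to the alkylidene phthalide, the alkyne may be hydrated instead, or the ring B benzyl ester may suffer acidolysis. The fallback replaces the protic activation by a halonium-triggered closure followed by reduction. It sets out from 23: iodine in CH2Cl2 at rt should give, with loss of the ester methyl group to iodide, the 4-iodoisocoumarin benzyl 3-[(6-hydroxy-4-iodo-1-oxo-3-pentyl-1H-isochromen-8-yl)oxy]-4,6-dimethoxy-2-pentylbenzoate F5. Palladium-catalysed hydrodeiodination (Pd(OAc)2, PPh3, HCO2H, Et3N, DMF, 60 °C) comes back at 24.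

Step 3. Formylation may occur between the two methoxy groups, or the Lewis acid may cleave the benzyl ester or the methoxy group beside it. The fallback installs the oxygen through a halide and a boronate without any Lewis acid. It sets out from 5: N-bromosuccinimide in MeCN should brominate the same ring position to give benzyl 3-bromo-4,6-dimethoxy-2-pentylbenzoate F6. Miyaura borylation (B2pin2, Pd(OAc)2, SPhos, KOAc, dioxane, 90 °C) should give benzyl 4,6-dimethoxy-2-pentyl-3-(4,4,5,5-tetramethyl-1,3,2-dioxaborolan-2-yl)benzoate F7. Oxidation with NaBO3·4H2O in THF/H2O at rt comes back at 8, bypassing 6 and 7.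

Further compounds

F1 | step 10 | methyl 3-bromopropiolate | COC(=O)C#CBr
F2 | step 10 | methyl 1-{3-[(benzyloxy)carbonyl]-4,6-dimethoxy-2-pentylphenoxy}-3-bromo-5-[(trimethylsilyl)oxy]bicyclo[2.2.2]octa-2,5-diene-2-carboxylate (racemic; one enantiomer written) | COC(=O)C1=C(Br)[C@@H]2CC[C@@]1(Oc3c(OC)cc(OC)c(C(=O)OCc4ccccc4)c3CCCCC)C=C2O[Si](C)(C)C
F3 | step 10 | methyl 2-{3-[(benzyloxy)carbonyl]-4,6-dimethoxy-2-pentylphenoxy}-6-bromo-4-[(trimethylsilyl)oxy]benzoate | COC(=O)c1c(Br)cc(O[Si](C)(C)C)cc1Oc1c(OC)cc(OC)c(C(=O)OCc2ccccc2)c1CCCCC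
F4 | step 10 | methyl 2-{3-[(benzyloxy)carbonyl]-4,6-dimethoxy-2-pentylphenoxy}-6-bromo-4-hydroxybenzoate | COC(=O)c1c(Br)cc(O)cc1Oc1c(OC)cc(OC)c(C(=O)OCc2ccccc2)c1CCCCC
F5 | step 11 | benzyl 3-[(6-hydroxy-4-iodo-1-oxo-3-pentyl-1H-isochromen-8-yl)oxy]-4,6-dimethoxy-2-pentylbenzoate | CCCCCc1oc(=O)c2c(Oc3c(OC)cc(OC)c(C(=O)OCc4ccccc4)c3CCCCC)cc(O)cc2c1I
F6 | step 3 | benzyl 3-bromo-4,6-dimethoxy-2-pentylbenzoate | CCCCCc1c(Br)c(OC)cc(OC)c1C(=O)OCc1ccccc1
F7 | step 3 | benzyl 4,6-dimethoxy-2-pentyl-3-(4,4,5,5-tetramethyl-1,3,2-dioxaborolan-2-yl)benzoate | CCCCCc1c(B2OC(C)(C)C(C)(C)O2)c(OC)cc(OC)c1C(=O)OCc1ccccc1
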